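**Retrosynthetic overview**
- The target is the ring-opened, O-acetylated form of a 3-alkyl-6,8-dihydroxy-3,4-dihydroisocoumarin. Hydrogenolysis of four benzyl groups, acetylation and saponification/benzyl ester formation lead back to the (3R)-lactone with all three hydroxyls benzylated.
- That lactone comes from the corresponding isocoumarin by enantioselective hydrogenation of C3=C4, which sets the only stereocentre (the acetoxy carbon C2' of the chain).
- The isocoumarin is cut at three bonds: aryl–C4, aryl–C1(carboxyl) and O2–C3. The pieces are a 3,5-bis(benzyloxy)aryne (from an ortho-silyl aryl triflate), a C13 terminal alkyne and CO2. The lactone is the only ring made (the benzene ring is bought) and it is opened again later.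
- The silyl triflate derives from 3,5-bis(benzyloxy)phenol (carbamate-directed ortho-silylation, then triflation). The alkyne derives from 11-bromoundecan-1-ol (acetylide alkylation, benzylation).
- Feature used: on the benzoic acid ring the carboxyl carbon (on C1) and the chain carbon C1' (on C6) sit on neighbouring ring carbons, with the C2 oxygen next to C1. This is the pattern a 3-alkoxy-distorted aryne gives when a nucleophile adds remote from the ether and an electrophile is taken up next to it. C2' lies where a six-membered lactone onto the carboxyl can close.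

Key step: step 6

Remark: the sense of induction of the ruthenium catalyst in step 7 cannot be read from the structure. The ligand antipodes written are those assumed to give 3R, and the mirror-image set is used if the first run shows the opposite sense. The R descriptor carries unchanged from the dihydroisocoumarin to the target, because the carbinol C–O bond is never broken and the CIP ranking (O > CH2Ar > chain CH2 > H) stays the same.

**Route**

Step 1
Reactants: 1 3,5-bis(benzyloxy)phenol
Product: 2 3,5-bis(benzyloxy)phenyl N-isopropylcarbamate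
Conditions: iPrNCO, Et3N (cat.), CH2Cl2, rt
Reagents that add atoms: isopropyl isocyanate CC(C)N=C=O
Why: Base-catalysed addition of the phenol to the isocyanate (carbamoylation) installs a strong ortho-directing group that can later be removed with amines under mild conditions.

Step 2
Reactants: 2 3,5-bis(benzyloxy)phenyl N-isopropylcarbamate
Product: 6 3,5-bis(benzyloxy)-2-(trimethylsilyl)phenyl N-isopropylcarbamate, via N-TBS carbamate 3 (not isolated), via aryllithium 4 (not isolated), via N-TBS C-TMS carbamate 5 (not isolated)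
Conditions: TBSOTf, TMEDA, Et2O, 0 °C to rt; n-BuLi, TMEDA, −78 °C; TMSCl, −78 °C to rt; cold aq NaHSO4
Reagents that add atoms: chlorotrimethylsilane C[Si](C)(C)Cl
Why: After in-situ N-silylation the carbamate directs ortho-lithiation (directed ortho-metalation) to C2, the position flanked by both the carbamate and a benzyloxy group, and TMSCl quenches the aryllithium at −78 °C before anionic Fries rearrangement or benzylic deprotonation should compete; the labile N–Si bond is lost on work-up.

Step 3
Reactants: 6 3,5-bis(benzyloxy)-2-(trimethylsilyl)phenyl N-isopropylcarbamate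
Product: 8 3,5-bis(benzyloxy)-2-(trimethylsilyl)phenyl trifluoromethanesulfonate, via silylphenol 7 (not isolated)
Conditions: DBU, Et2NH, MeCN, 40 °C; then PhNTf2, rt
Reagents that add atoms: N-phenylbis(trifluoromethanesulfonimide) O=S(=O)(N(c1ccccc1)S(=O)(=O)C(F)(F)F)C(F)(F)F
Why: DBU deprotonates the carbamate N–H and the phenoxide is expelled (E1cB loss of isopropyl isocyanate, trapped by Et2NH as a urea); triflation in the same flask avoids isolating the electron-rich, acid-sensitive silylphenol.

Step 4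
Reactants: 9 11-bromoundecan-1-ol
Product: 10 tridec-12-yn-1-ol
Conditions: LiC≡CH·H2NCH2CH2NH2 (3 equiv), DMSO, 0 °C to rt
Reagents that add atoms: lithium acetylide (ethylenediamine complex) [Li+].[C-]#C
Why: SN2 alkylation of lithium acetylide by the primary bromide; the first equivalent only deprotonates the hydroxyl, and the alkoxide returns to the alcohol on work-up.

Step 5
Reactants: 10 tridec-12-yn-1-ol; 11 benzyl bromide
Product: 12 benzyl tridec-12-ynyl ether
Conditions: NaH (1.1 equiv), THF/DMF, 0 °C; BnBr, Bu4NI (cat.), rt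
Reagents that add atoms: benzyl bromide BrCc1ccccc1
Why: Williamson etherification; alkoxide formation is far faster than deprotonation of the alkyne C–H, so only oxygen is benzylated.

Step 6
Reactants: 8 3,5-bis(benzyloxy)-2-(trimethylsilyl)phenyl trifluoromethanesulfonate; 12 benzyl tridec-12-ynyl ether; 13 carbon dioxide
Product: 15 6,8-bis(benzyloxy)-3-[11-(benzyloxy)undecyl]-1H-isochromen-1-one, via aryne 14 (not isolated)
Conditions: IPrCuCl (10 mol %), CsF (3 equiv), CO2 (1 atm), MeCN, 60 °C, slow addition of 8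
Reagents that add atoms: carbon dioxide O=C=O
Why: Fluoride removes the trimethylsilyl group of 8 with loss of triflate to give aryne 14, and the IPr-copper acetylide formed from 12 adds across the strained triple bond, the alkynyl carbon bonding to the aryne carbon remote from the flanking benzyloxy group (the former C–OTf carbon) and copper ending on the carbon between the new alkynyl group and that ether. This arylcopper inserts CO2 to a copper benzoate, whose carboxylate oxygen attacks the outer alkyne carbon in a 6-endo-dig closure that forms the lactone ring (the only ring made), and protonation of the C4–Cu bond by another molecule of 12 releases 15 and returns the copper acetylide. The closest known reaction type is the copper–NHC-catalysed three-component coupling of arynes, terminal alkynes and CO2 to isocoumarins, used here with a 3,5-dialkoxyaryne and an aliphatic alkyne. No stereocentre is formed. The step needs regioselective acetylide addition, which the benzyloxy group next to the aryne secures by distorting the triple bond so that the remote carbon is the electrophilic one, the same bias that 3-alkoxyarynes show towards other nucleophiles. It also needs CO2 capture to outrun protonation of the hindered arylcopper (CO2-saturated MeCN, slow addition of 8) and 6-endo to outrun 5-exo closure, for which the bulky carbene ligand on copper is relied on.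

Step 7
Reactants: 15 6,8-bis(benzyloxy)-3-[11-(benzyloxy)undecyl]-1H-isochromen-1-one
Product: 16 (3R)-6,8-bis(benzyloxy)-3-[11-(benzyloxy)undecyl]-3,4-dihydro-1H-isochromen-1-one
Conditions: H2 (50 bar), Ru(2-methylallyl)2(cod) (5 mol %), SINpEt·HBF4 (1,3-bis[(1S)-1-(1-naphthyl)ethyl]-4,5-dihydroimidazolium tetrafluoroborate), KOtBu, (S,S)-1,2-diphenylethylenediamine, toluene/n-hexane, 25 °C
Reagents that add atoms: none
Why: Enantioselective hydrogenation of the C3=C4 bond of an isocoumarin by a chiral ruthenium–NHC–diamine catalyst is a known reaction of 3-alkylisocoumarins, 8-alkoxy examples included; the C3 stereocentre is set by catalyst control (ligand antipode chosen for 3R), and the benzyl ethers should not be touched by this homogeneous catalyst.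

Step 8
Reactants: 16 (3R)-6,8-bis(benzyloxy)-3-[11-(benzyloxy)undecyl]-3,4-dihydro-1H-isochromen-1-one; 11 benzyl bromide
Product: 18 benzyl 2,4-bis(benzyloxy)-6-[(2R)-13-(benzyloxy)-2-hydroxytridecyl]benzoate, via lithium carboxylate 17 (not isolated)
Conditions: LiOH·H2O, THF/H2O, 50 °C; solid CO2 to pH 8, evaporate; BnBr, DMF, rt
Reagents that add atoms: lithium hydroxide [Li+].[OH-]; benzyl bromide BrCc1ccccc1
Why: Saponification opens the lactone and the carboxylate is alkylated by BnBr (SN2) without ever being acidified, so the hydroxy acid cannot re-lactonise; the carbinol C–O bond is not touched and the R configuration is kept.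

Step 9
Reactants: 18 benzyl 2,4-bis(benzyloxy)-6-[(2R)-13-(benzyloxy)-2-hydroxytridecyl]benzoate
Product: 19 benzyl 2-[(2R)-2-acetoxy-13-(benzyloxy)tridecyl]-4,6-bis(benzyloxy)benzoate
Conditions: Ac2O, pyridine, DMAP (cat.), CH2Cl2, 0 °C to rt, on crude 18
Reagents that add atoms: acetic anhydride CC(=O)OC(C)=O
Why: DMAP-catalysed acetylation of the secondary alcohol, run at once on crude material so that the free hydroxyl has no time to attack the hindered, di-ortho-substituted benzyl ester.

Step 10
Reactants: 19 benzyl 2-[(2R)-2-acetoxy-13-(benzyloxy)tridecyl]-4,6-bis(benzyloxy)benzoate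
Product: 20 2-[(2R)-2-acetoxy-13-hydroxytridecyl]-4,6-dihydroxybenzoic acid
Conditions: H2 (1 atm), 10% Pd/C, EtOAc/THF, rt
Reagents that add atoms: none
Why: Hydrogenolysis over Pd/C removes the two aryl benzyl ethers, the alkyl benzyl ether and the benzyl ester in one neutral operation, which should leave the secondary acetate and the non-benzylic stereocentre untouched.

**Compound list**
1 | 3,5-bis(benzyloxy)phenol | Oc1cc(OCc2ccccc2)cc(OCc2ccccc2)c1 | starting material
2 | 3,5-bis(benzyloxy)phenyl N-isopropylcarbamate | CC(C)NC(=O)Oc1cc(OCc2ccccc2)cc(OCc2ccccc2)c1 | intermediate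
3 | 3,5-bis(benzyloxy)phenyl N-(tert-butyldimethylsilyl)-N-isopropylcarbamate | CC(C)N(C(=O)Oc1cc(OCc2ccccc2)cc(OCc2ccccc2)c1)[Si](C)(C)C(C)(C)C | intermediate
4 | 2-lithio-3,5-bis(benzyloxy)phenyl N-(tert-butyldimethylsilyl)-N-isopropylcarbamate | [Li]c1c(OC(=O)N(C(C)C)[Si](C)(C)C(C)(C)C)cc(OCc2ccccc2)cc1OCc1ccccc1 | intermediate
5 | 3,5-bis(benzyloxy)-2-(trimethylsilyl)phenyl N-(tert-butyldimethylsilyl)-N-isopropylcarbamate | CC(C)N(C(=O)Oc1cc(OCc2ccccc2)cc(OCc2ccccc2)c1[Si](C)(C)C)[Si](C)(C)C(C)(C)C | intermediate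
6 | 3,5-bis(benzyloxy)-2-(trimethylsilyl)phenyl N-isopropylcarbamate | CC(C)NC(=O)Oc1cc(OCc2ccccc2)cc(OCc2ccccc2)c1[Si](C)(C)C | intermediate
7 | 3,5-bis(benzyloxy)-2-(trimethylsilyl)phenol | C[Si](C)(C)c1c(O)cc(OCc2ccccc2)cc1OCc1ccccc1 | intermediate
8 | 3,5-bis(benzyloxy)-2-(trimethylsilyl)phenyl trifluoromethanesulfonate | C[Si](C)(C)c1c(OS(=O)(=O)C(F)(F)F)cc(OCc2ccccc2)cc1OCc1ccccc1 | intermediate
9 | 11-bromoundecan-1-ol | OCCCCCCCCCCCBr | starting material
10 | tridec-12-yn-1-ol | C#CCCCCCCCCCCCO | intermediate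
11 | benzyl bromide | BrCc1ccccc1 | starting material
12 | benzyl tridec-12-ynyl ether | C#CCCCCCCCCCCCOCc1ccccc1 | intermediate
13 | carbon dioxide | O=C=O | starting material
14 | 3,5-bis(benzyloxy)benzyne | C1#CC(OCc2ccccc2)=CC(OCc2ccccc2)=C1 | intermediate
15 | 6,8-bis(benzyloxy)-3-[11-(benzyloxy)undecyl]-1H-isochromen-1-one | O=C1OC(CCCCCCCCCCCOCc2ccccc2)=Cc2cc(OCc3ccccc3)cc(OCc3ccccc3)c12 | intermediate
16 | (3R)-6,8-bis(benzyloxy)-3-[11-(benzyloxy)undecyl]-3,4-dihydro-1H-isochromen-1-one | O=C1O[C@H](CCCCCCCCCCCOCc2ccccc2)Cc2cc(OCc3ccccc3)cc(OCc3ccccc3)c12 | intermediate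
17 | lithium 2,4-bis(benzyloxy)-6-[(2R)-13-(benzyloxy)-2-hydroxytridecyl]benzoate | [Li+].O[C@H](CCCCCCCCCCCOCc1ccccc1)Cc1cc(OCc2ccccc2)cc(OCc2ccccc2)c1C(=O)[O-] | intermediate
18 | benzyl 2,4-bis(benzyloxy)-6-[(2R)-13-(benzyloxy)-2-hydroxytridecyl]benzoate | O[C@H](CCCCCCCCCCCOCc1ccccc1)Cc1cc(OCc2ccccc2)cc(OCc2ccccc2)c1C(=O)OCc1ccccc1 | intermediate
19 | benzyl 2-[(2R)-2-acetoxy-13-(benzyloxy)tridecyl]-4,6-bis(benzyloxy)benzoate | CC(=O)O[C@H](CCCCCCCCCCCOCc1ccccc1)Cc1cc(OCc2ccccc2)cc(OCc2ccccc2)c1C(=O)OCc1ccccc1 | intermediate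
20 | 2-[(2R)-2-acetoxy-13-hydroxytridecyl]-4,6-dihydroxybenzoic acid | CC(=O)O[C@H](CCCCCCCCCCCO)Cc1cc(O)cc(O)c1C(=O)O | target

**Totals**
Total step count: 10. Longest linear sequence: 8 steps (1, 2, 3, 6, 7, 8, 9, 10).

**Steps most likely to fail**

Step 6. What may go wrong:
- loss of regiocontrol in the acetylide addition to the unsymmetrical aryne;
- protonation of the hindered arylcopper before it takes up CO2, which would give the simple aryl alkyne;
- 5-exo closure to an alkylidene phthalide;
- consumption of the aryne by fluoride or by itself.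

Fallback (from 12, back at 15): the ring substitution is fixed in a benzoate and the three bonds are made one after another. Commercial methyl 2,4,6-trihydroxybenzoate is benzylated twice (BnBr 2 equiv, K2CO3, acetone; the hydrogen-bonded hydroxyl stays free) to methyl 2,4-bis(benzyloxy)-6-hydroxybenzoate F1. Triflation (Tf2O, pyridine, CH2Cl2) gives methyl 2,4-bis(benzyloxy)-6-{[(trifluoromethyl)sulfonyl]oxy}benzoate F2. Sonogashira coupling of F2 with 12 (PdCl2(PPh3)2, CuI, Et3N, DMF, 60 °C) gives methyl 2,4-bis(benzyloxy)-6-[13-(benzyloxy)tridec-1-yn-1-yl]benzoate F3. Iodocyclisation (I2, NaHCO3, MeCN; 6-endo attack of the ester carbonyl oxygen, loss of MeI) gives 6,8-bis(benzyloxy)-3-[11-(benzyloxy)undecyl]-4-iodo-1H-isochromen-1-one F4. Reductive removal of iodine (Pd(PPh3)4, HCO2Na, DMF) gives 15.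

Step 7. What may go wrong: poor facial selectivity with the long-chain, 6,8-dibenzyloxy substrate, or slow turnover of the catalyst on this hindered enol lactone.

Fallback (from 12, back at 20): the stereocentre is taken from a resolved epoxide instead of a hydrogenation.
- Semi-hydrogenation of 12 (H2, Pd/CaCO3 poisoned with Pb(OAc)2, quinoline) gives 13-(benzyloxy)tridec-1-ene F5.
- mCPBA gives rac-2-[11-(benzyloxy)undecyl]oxirane F6.
- Hydrolytic kinetic resolution with (salen)Co(OAc) and 0.55 equiv of water, using the catalyst antipode that leaves the R epoxide (expected to be the R,R complex), gives (2R)-2-[11-(benzyloxy)undecyl]oxirane F7.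
- The Grignard reagent from commercial 1-bromo-3,5-bis(benzyloxy)benzene opens F7 at the terminal carbon (CuI cat., THF, −30 °C) to (2R)-1-[3,5-bis(benzyloxy)phenyl]-13-(benzyloxy)tridecan-2-ol F8.
- Acetylation (Ac2O, pyridine, DMAP) gives (2R)-1-[3,5-bis(benzyloxy)phenyl]-13-(benzyloxy)tridecan-2-yl acetate F9.
- Vilsmeier–Haack formylation (POCl3, DMF), expected mainly at the ring position ortho to the chain and para to a benzyloxy group, gives (2R)-1-[3,5-bis(benzyloxy)-2-formylphenyl]-13-(benzyloxy)tridecan-2-yl acetate F10.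
- Pinnick oxidation (NaClO2, NaH2PO4, 2-methyl-2-butene, t-BuOH/H2O) gives 2-[(2R)-2-acetoxy-13-(benzyloxy)tridecyl]-4,6-bis(benzyloxy)benzoic acid F11.
- Hydrogenolysis under the conditions of step 10 gives 20.

Step 8. What may go wrong: the lactone re-closes when the liberated C2' hydroxyl attacks the new benzyl ester (loss of benzyl alcohol) during alkylation or concentration, or the free hydroxyl is benzylated by residual hydroxide.

Fallback (from 16, back at 20): the carboxyl carbon is taken through the alcohol oxidation level, where no lactone can form.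
- LiAlH4 (THF, 0 °C) reduces 16 to (2R)-1-[3,5-bis(benzyloxy)-2-(hydroxymethyl)phenyl]-13-(benzyloxy)tridecan-2-ol F12.
- The primary benzylic hydroxyl is silylated selectively (TBSCl, imidazole, CH2Cl2, 0 °C) to (2R)-1-[3,5-bis(benzyloxy)-2-({[tert-butyl(dimethyl)silyl]oxy}methyl)phenyl]-13-(benzyloxy)tridecan-2-ol F13.
- Acetylation (Ac2O, pyridine, DMAP) gives (2R)-1-[3,5-bis(benzyloxy)-2-({[tert-butyl(dimethyl)silyl]oxy}methyl)phenyl]-13-(benzyloxy)tridecan-2-yl acetate F14.
- Buffered desilylation (TBAF/AcOH, THF, 0 °C) gives (2R)-1-[3,5-bis(benzyloxy)-2-(hydroxymethyl)phenyl]-13-(benzyloxy)tridecan-2-yl acetate F15.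
- MnO2 (CH2Cl2) oxidises F15 to the aldehyde (2R)-1-[3,5-bis(benzyloxy)-2-formylphenyl]-13-(benzyloxy)tridecan-2-yl acetate F10.
- Pinnick oxidation gives 2-[(2R)-2-acetoxy-13-(benzyloxy)tridecyl]-4,6-bis(benzyloxy)benzoic acid F11, and hydrogenolysis as in step 10 gives 20.

Further compounds
F1 | step 6 | methyl 2,4-bis(benzyloxy)-6-hydroxybenzoate | COC(=O)c1c(O)cc(OCc2ccccc2)cc1OCc1ccccc1
F2 | step 6 | methyl 2,4-bis(benzyloxy)-6-{[(trifluoromethyl)sulfonyl]oxy}benzoate | COC(=O)c1c(OS(=O)(=O)C(F)(F)F)cc(OCc2ccccc2)cc1OCc1ccccc1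
F3 | step 6 | methyl 2,4-bis(benzyloxy)-6-[13-(benzyloxy)tridec-1-yn-1-yl]benzoate | COC(=O)c1c(C#CCCCCCCCCCCCOCc2ccccc2)cc(OCc2ccccc2)cc1OCc1ccccc1
F4 | step 6 | 6,8-bis(benzyloxy)-3-[11-(benzyloxy)undecyl]-4-iodo-1H-isochromen-1-one | O=C1OC(CCCCCCCCCCCOCc2ccccc2)=C(I)c2cc(OCc3ccccc3)cc(OCc3ccccc3)c12
F5 | step 7 | 13-(benzyloxy)tridec-1-ene | C=CCCCCCCCCCCCOCc1ccccc1
F6 | step 7 | rac-2-[11-(benzyloxy)undecyl]oxirane | C1OC1CCCCCCCCCCCOCc1ccccc1
F7 | step 7 | (2R)-2-[11-(benzyloxy)undecyl]oxirane | O1[C@H](CCCCCCCCCCCOCc2ccccc2)C1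
F8 | step 7 | (2R)-1-[3,5-bis(benzyloxy)phenyl]-13-(benzyloxy)tridecan-2-ol | O[C@H](CCCCCCCCCCCOCc1ccccc1)Cc1cc(OCc2ccccc2)cc(OCc2ccccc2)c1
F9 | step 7 | (2R)-1-[3,5-bis(benzyloxy)phenyl]-13-(benzyloxy)tridecan-2-yl acetate | CC(=O)O[C@H](CCCCCCCCCCCOCc1ccccc1)Cc1cc(OCc2ccccc2)cc(OCc2ccccc2)c1
F10 | step 7 | (2R)-1-[3,5-bis(benzyloxy)-2-formylphenyl]-13-(benzyloxy)tridecan-2-yl acetate | CC(=O)O[C@H](CCCCCCCCCCCOCc1ccccc1)Cc1cc(OCc2ccccc2)cc(OCc2ccccc2)c1C=O
F11 | step 7 | 2-[(2R)-2-acetoxy-13-(benzyloxy)tridecyl]-4,6-bis(benzyloxy)benzoic acid | CC(=O)O[C@H](CCCCCCCCCCCOCc1ccccc1)Cc1cc(OCc2ccccc2)cc(OCc2ccccc2)c1C(=O)O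
F12 | step 8 | (2R)-1-[3,5-bis(benzyloxy)-2-(hydroxymethyl)phenyl]-13-(benzyloxy)tridecan-2-ol | O[C@H](CCCCCCCCCCCOCc1ccccc1)Cc1cc(OCc2ccccc2)cc(OCc2ccccc2)c1CO
F13 | step 8 | (2R)-1-[3,5-bis(benzyloxy)-2-({[tert-butyl(dimethyl)silyl]oxy}methyl)phenyl]-13-(benzyloxy)tridecan-2-ol | O[C@H](CCCCCCCCCCCOCc1ccccc1)Cc1cc(OCc2ccccc2)cc(OCc2ccccc2)c1CO[Si](C)(C)C(C)(C)C
F14 | step 8 | (2R)-1-[3,5-bis(benzyloxy)-2-({[tert-butyl(dimethyl)silyl]oxy}methyl)phenyl]-13-(benzyloxy)tridecan-2-yl acetate | CC(=O)O[C@H](CCCCCCCCCCCOCc1ccccc1)Cc1cc(OCc2ccccc2)cc(OCc2ccccc2)c1CO[Si](C)(C)C(C)(C)C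
F15 | step 8 | (2R)-1-[3,5-bis(benzyloxy)-2-(hydroxymethyl)phenyl]-13-(benzyloxy)tridecan-2-yl acetate | CC(=O)O[C@H](CCCCCCCCCCCOCc1ccccc1)Cc1cc(OCc2ccccc2)cc(OCc2ccccc2)c1CO
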